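Everything rests on cutting the dihydrofuran ring at O1–C2 and C2–C3. C2 is bonded only to O1, C3 and the carbinol carbon, so it can arrive as the carbon of an ester-stabilised sulfonium ylide and be inserted into an ortho-quinone methide made of C3, C3a, C7a and O1 of ring A (the benzofuran benzene ring). One operation forms both bonds, closes the five-membered ring and sets the only stereocentre, (R) at C2, under control of a chiral thiolanium ylide. The precursor is a 2-(tosylmethyl)phenol with benzyloxy at the future C6 and bromine at the future C5; the bromine blocks methide self-alkylation and later becomes the acetyl group.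

Key step: step 7

Atom labels O1, C2, C3, C3a, C4 to C7 and C7a are those of the 2,3-dihydro-1-benzofuran unit of the target; ring A is its benzene ring.
Assumption: the (2R,5R) thiolane is taken to deliver the (R) centre; if the sense of induction proves opposite, the (2S,5S) thiolane, made in the same two steps from (2R,5R)-hexane-2,5-diol, is used and nothing else changes.

Step 1
Reactants: 1 5-bromo-2,4-dihydroxybenzaldehyde
Product: 2 4-(benzyloxy)-5-bromo-2-hydroxybenzaldehyde
Conditions: BnBr (1.05 equiv), NaHCO3 (1.5 equiv), KI (0.1 equiv), MeCN, 80 °C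
Reagents that add atoms: benzyl bromide, BrCc1ccccc1
Why: Williamson etherification under a weak base should alkylate only the 4-hydroxyl, the more acidic one (para to the aldehyde, ortho to bromine), because the 2-hydroxyl is held in a hydrogen bond to the aldehyde.

Step 2
Reactants: 2 4-(benzyloxy)-5-bromo-2-hydroxybenzaldehyde
Product: 3 5-(benzyloxy)-4-bromo-2-(hydroxymethyl)phenol
Conditions: NaBH4 (1.5 equiv), THF/MeOH, 0 °C
Reagents that add atoms: none
Why: Borohydride reduction of the aldehyde to the benzylic alcohol leaves the aryl bromide and the benzyl ether alone, and the acid-sensitive salicyl alcohol is carried on without purification.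

Step 3
Reactants: 3 5-(benzyloxy)-4-bromo-2-(hydroxymethyl)phenol; 4 sodium p-toluenesulfinate
Product: 5 5-(benzyloxy)-4-bromo-2-(tosylmethyl)phenol
Conditions: TolSO2Na (3 equiv), HCO2H/H2O/THF, rt
Reagents that add atoms: none
Why: Acid-promoted SN1-type substitution, in which the benzylic alcohol, activated by the ortho hydroxyl and the para benzyloxy group, ionises and is captured at sulfur by the sulfinate to give the stable sulfone, while the bromine keeps the ring carbon para to the hydroxyl from competing as a nucleophile.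

Step 4
Reactants: 6 (2S,5S)-hexane-2,5-diol
Product: 8 (2S,5S)-hexane-2,5-diyl dimethanesulfonate, via monomesylate 7 (not isolated)
Conditions: MsCl (2.4 equiv), Et3N (3 equiv), CH2Cl2, 0 °C
Reagents that add atoms: methanesulfonyl chloride, CS(=O)(=O)Cl
Why: O-Sulfonylation of both secondary alcohols breaks no bond to a stereocentre, so both centres keep their configuration.

Step 5
Reactants: 8 (2S,5S)-hexane-2,5-diyl dimethanesulfonate
Product: 10 (2R,5R)-2,5-dimethylthiolane, via mesyloxy thiolate 9 (not isolated)
Conditions: Na2S·9H2O (1.3 equiv), EtOH, rt to 40 °C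
Reagents that add atoms: sodium sulfide, [Na+].[Na+].[S-2]
Why: Two SN2 displacements by sulfur, the second a 5-exo-tet ring closure, each run with inversion and should turn the (S,S) dimesylate into the trans (R,R) thiolane.

Step 6
Reactants: 10 (2R,5R)-2,5-dimethylthiolane; 11 ethyl bromoacetate
Product: 12 (2R,5R)-1-(2-ethoxy-2-oxoethyl)-2,5-dimethylthiolan-1-ium bromide
Conditions: acetone, rt, 48 h, salt collected by filtration
Reagents that add atoms: none
Why: SN2 S-alkylation of the sulfide by the activated α-bromo ester; the twofold symmetry of the thiolane makes its two sulfur lone pairs equivalent, so only one sulfonium salt can form.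

Step 7
Reactants: 5 5-(benzyloxy)-4-bromo-2-(tosylmethyl)phenol; 12 (2R,5R)-1-(2-ethoxy-2-oxoethyl)-2,5-dimethylthiolan-1-ium bromide
Product: 16 ethyl (2R)-6-(benzyloxy)-5-bromo-2,3-dihydro-1-benzofuran-2-carboxylate, via sulfonium ylide 13 (not isolated), via ortho-quinone methide 14 (not isolated), via betaine 15 (not isolated)
Conditions: 12 (1.3 equiv), Cs2CO3 (3 equiv), CH2Cl2, −20 °C, slow addition of 5, then 0 °C
Reagents that add atoms: none
Why: Proposed new method: Cs2CO3 turns salt 12 into the ester-stabilised ylide 13 and phenol 5, by 1,4-elimination of p-toluenesulfinate, into ortho-quinone methide 14; the ylide carbon adds to the exocyclic methylene (C2–C3 formed, ring A rearomatised) to give betaine 15, whose phenoxide then displaces the thiolane at C2 (O1–C2 formed). The closest known reaction type is the (4+1) annulation of ortho-quinone methides generated in situ with ester-stabilised sulfonium ylides, which is racemic for methides without a benzylic substituent and enantioselective only where a substituent at the future C3 is present; control of a lone C2 centre by the sulfide alone is the untested part. The dihydrofuran ring closes by 5-exo-tet SN2 displacement with inversion at the former ylide carbon, so that the (S)-configured betaine gives the (R) centre. That centre is controlled only by the trans-2,5-dimethylthiolanium group: its twofold symmetry allows a single ylide, the methyl groups flanking sulfur shield one face of the ylide carbon in the addition, and, if 15 epimerises through reversible deprotonation, the same groups should make one epimer close faster. The step needs enantioface selectivity and ylide addition ahead of methide self-alkylation; the first is served by low temperature and a ring closure that either outruns epimerisation or discriminates between the epimers, the second by the bromine at the future C5, which blocks the nucleophilic ring carbon para to the phenoxide oxygen, by the excess of ylide and by slow addition of 5.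

Step 8
Reactants: 16 ethyl (2R)-6-(benzyloxy)-5-bromo-2,3-dihydro-1-benzofuran-2-carboxylate
Product: 18 2-[(2R)-6-(benzyloxy)-5-bromo-2,3-dihydro-1-benzofuran-2-yl]propan-2-ol, via methyl ketone 17 (not isolated)
Conditions: CH3MgBr (3.5 equiv), THF, −20 to 0 °C; then aq. NH4Cl
Reagents that add atoms: methylmagnesium bromide, C[Mg]Br
Why: Double Grignard addition to the ester through ketone 17, in which chelation by O1 should speed carbonyl addition of the small, weakly basic reagent past enolisation so that the C2 centre keeps its configuration, while the aryl bromide does not exchange with CH3MgBr.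

Step 9
Reactants: 18 2-[(2R)-6-(benzyloxy)-5-bromo-2,3-dihydro-1-benzofuran-2-yl]propan-2-ol
Product: 20 1-[(2R)-6-(benzyloxy)-2-(2-hydroxypropan-2-yl)-2,3-dihydro-1-benzofuran-5-yl]ethan-1-one, via enol ether 19 (not isolated)
Conditions: tributyl(1-ethoxyvinyl)stannane (1.5 equiv), Pd(PPh3)4 (5 mol %), toluene, 100 °C; then 1 M HCl, THF, rt
Reagents that add atoms: tributyl(1-ethoxyvinyl)stannane, CCCC[Sn](CCCC)(CCCC)C(=C)OCC; water, O
Why: Stille coupling of the aryl bromide with a masked acetyl anion, followed by mild hydrolysis of enol ether 19, should place the acetyl group exactly at C5 without any Lewis acid, so the tertiary alcohol, the benzyl ether and the C2 centre are not touched.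

Step 10
Reactants: 20 1-[(2R)-6-(benzyloxy)-2-(2-hydroxypropan-2-yl)-2,3-dihydro-1-benzofuran-5-yl]ethan-1-one
Product: 21 1-[(2R)-6-hydroxy-2-(2-hydroxypropan-2-yl)-2,3-dihydro-1-benzofuran-5-yl]ethan-1-one
Conditions: H2 (1 atm), 10% Pd/C, EtOAc, rt
Reagents that add atoms: none
Why: Catalytic hydrogenolysis of the benzyl ether should be faster than reduction of the aryl ketone, and the O1–C2 bond is not benzylic, so both survive if hydrogen uptake is followed and stopped.

Step 11
Reactants: 21 1-[(2R)-6-hydroxy-2-(2-hydroxypropan-2-yl)-2,3-dihydro-1-benzofuran-5-yl]ethan-1-one; 22 2,2-dimethylchroman-6-carbaldehyde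
Product: 24 (2E)-3-(2,2-dimethyl-3,4-dihydro-2H-1-benzopyran-6-yl)-1-[(2R)-6-hydroxy-2-(2-hydroxypropan-2-yl)-2,3-dihydro-1-benzofuran-5-yl]prop-2-en-1-one (the target), via aldol adduct 23 (not isolated)
Conditions: KOH (50% aq, 10 equiv), EtOH, rt; then 1 M HCl to pH 5, 0 °C
Reagents that add atoms: none
Why: Claisen–Schmidt condensation, in which the enolate of the methyl ketone adds to the non-enolisable aldehyde and aldol 23 loses water by E1cB to the conjugated enone of thermodynamic (E) geometry, while C2 has no acidic hydrogen and strong base holds the product as the open phenoxide and not as the flavanone.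

Compound list
1 | 5-bromo-2,4-dihydroxybenzaldehyde | O=Cc1cc(Br)c(O)cc1O | starting material
2 | 4-(benzyloxy)-5-bromo-2-hydroxybenzaldehyde | O=Cc1cc(Br)c(OCc2ccccc2)cc1O | intermediate
3 | 5-(benzyloxy)-4-bromo-2-(hydroxymethyl)phenol | OCc1cc(Br)c(OCc2ccccc2)cc1O | intermediate
4 | sodium p-toluenesulfinate (sodium 4-methylbenzenesulfinate) | Cc1ccc(cc1)S(=O)[O-].[Na+] | starting material
5 | 5-(benzyloxy)-4-bromo-2-(tosylmethyl)phenol | Cc1ccc(cc1)S(=O)(=O)Cc1cc(Br)c(OCc2ccccc2)cc1O | intermediate
6 | (2S,5S)-hexane-2,5-diol | C[C@H](O)CC[C@H](C)O | starting material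
7 | (2S,5S)-5-hydroxyhexan-2-yl methanesulfonate (monomesylate) | C[C@H](O)CC[C@H](C)OS(C)(=O)=O | intermediate (not isolated)
8 | (2S,5S)-hexane-2,5-diyl dimethanesulfonate | C[C@H](OS(C)(=O)=O)CC[C@H](C)OS(C)(=O)=O | intermediate
9 | sodium (2R,5S)-5-[(methanesulfonyl)oxy]hexane-2-thiolate (mesyloxy thiolate) | C[C@@H]([S-])CC[C@H](C)OS(C)(=O)=O.[Na+] | intermediate (not isolated)
10 | (2R,5R)-2,5-dimethylthiolane | C[C@@H]1CC[C@@H](C)S1 | intermediate
11 | ethyl bromoacetate | CCOC(=O)CBr | starting material
12 | (2R,5R)-1-(2-ethoxy-2-oxoethyl)-2,5-dimethylthiolan-1-ium bromide | CCOC(=O)C[S+]1[C@H](C)CC[C@H]1C.[Br-] | intermediate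
13 | ethyl 2-[(2R,5R)-2,5-dimethylthiolan-1-ium-1-yl]acetate ylide (sulfonium ylide) | CCOC(=O)[CH-][S+]1[C@H](C)CC[C@H]1C | intermediate (not isolated)
14 | 3-(benzyloxy)-4-bromo-6-methylidenecyclohexa-2,4-dien-1-one (ortho-quinone methide) | C=C1C=C(Br)C(OCc2ccccc2)=CC1=O | intermediate (not isolated)
15 | 4-(benzyloxy)-5-bromo-2-{(2S)-2-[(2R,5R)-2,5-dimethylthiolan-1-ium-1-yl]-3-ethoxy-3-oxopropyl}phenolate (betaine) | CCOC(=O)[C@H](Cc1cc(Br)c(OCc2ccccc2)cc1[O-])[S+]1[C@H](C)CC[C@H]1C | intermediate (not isolated)
16 | ethyl (2R)-6-(benzyloxy)-5-bromo-2,3-dihydro-1-benzofuran-2-carboxylate | CCOC(=O)[C@H]1Cc2cc(Br)c(OCc3ccccc3)cc2O1 | intermediate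
17 | 1-[(2R)-6-(benzyloxy)-5-bromo-2,3-dihydro-1-benzofuran-2-yl]ethan-1-one (methyl ketone) | CC(=O)[C@H]1Cc2cc(Br)c(OCc3ccccc3)cc2O1 | intermediate (not isolated)
18 | 2-[(2R)-6-(benzyloxy)-5-bromo-2,3-dihydro-1-benzofuran-2-yl]propan-2-ol | CC(C)(O)[C@H]1Cc2cc(Br)c(OCc3ccccc3)cc2O1 | intermediate
19 | 2-[(2R)-6-(benzyloxy)-5-(1-ethoxyethenyl)-2,3-dihydro-1-benzofuran-2-yl]propan-2-ol (enol ether) | CC(C)(O)[C@H]1Cc2cc(C(=C)OCC)c(OCc3ccccc3)cc2O1 | intermediate (not isolated)
20 | 1-[(2R)-6-(benzyloxy)-2-(2-hydroxypropan-2-yl)-2,3-dihydro-1-benzofuran-5-yl]ethan-1-one | CC(C)(O)[C@H]1Cc2cc(C(C)=O)c(OCc3ccccc3)cc2O1 | intermediate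
21 | 1-[(2R)-6-hydroxy-2-(2-hydroxypropan-2-yl)-2,3-dihydro-1-benzofuran-5-yl]ethan-1-one | CC(C)(O)[C@H]1Cc2cc(C(C)=O)c(O)cc2O1 | intermediate
22 | 2,2-dimethylchroman-6-carbaldehyde (2,2-dimethyl-3,4-dihydro-2H-1-benzopyran-6-carbaldehyde) | CC1(C)CCc2cc(C=O)ccc2O1 | starting material
23 | 3-(2,2-dimethyl-3,4-dihydro-2H-1-benzopyran-6-yl)-3-hydroxy-1-[(2R)-6-hydroxy-2-(2-hydroxypropan-2-yl)-2,3-dihydro-1-benzofuran-5-yl]propan-1-one (aldol adduct, both carbinol epimers) | CC1(C)CCc2cc(C(O)CC(=O)c3cc4c(cc3O)O[C@@H](C(C)(C)O)C4)ccc2O1 | intermediate (not isolated)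
24 | (2E)-3-(2,2-dimethyl-3,4-dihydro-2H-1-benzopyran-6-yl)-1-[(2R)-6-hydroxy-2-(2-hydroxypropan-2-yl)-2,3-dihydro-1-benzofuran-5-yl]prop-2-en-1-one | CC1(C)CCc2cc(/C=C/C(=O)c3cc4c(cc3O)O[C@@H](C(C)(C)O)C4)ccc2O1 | target

Total step count: 11 (steps 1 to 3 make the sulfone, steps 4 to 6 the sulfonium salt, step 7 joins them, steps 8 to 11 finish).
Longest linear sequence: 8 steps (steps 1, 2, 3, 7, 8, 9, 10, 11; the branch through steps 4, 5, 6 is equally long).

Steps most likely to fail

Step 7 (the proposed new method). The enantiomeric purity could come out low for three reasons: weak facial discrimination in the ylide addition, equilibration of betaine 15 without a useful rate difference in ring closure, or slow base-induced erosion of the new centre. Oligomerisation of the methide would instead cost material. The enantiomeric purity of 16 and 18 should be measured by HPLC on a chiral phase before going on. The fallback uses known chemistry and obtains the stereocentre by separation instead of induction. Setting out from sulfone 5, the racemic (4+1) annulation with the commercial achiral ylide ethyl 2-(dimethylsulfuranylidene)acetate and Cs2CO3 in CH2Cl2 at rt should run through ortho-quinone methide 14 and the racemic betaine 4-(benzyloxy)-5-bromo-2-[2-(dimethylsulfonio)-3-ethoxy-3-oxopropyl]phenolate F1 to racemic ethyl 6-(benzyloxy)-5-bromo-2,3-dihydro-1-benzofuran-2-carboxylate F2. Preparative chromatography on a chiral stationary phase (amylose tris(3,5-dimethylphenylcarbamate), supercritical CO2/MeOH) then separates the enantiomers; the (R) ester is 16, where the route is rejoined. The unwanted ethyl (2S)-6-(benzyloxy)-5-bromo-2,3-dihydro-1-benzofuran-2-carboxylate F3 can be racemised with catalytic NaOEt in EtOH and returned to the separation.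

Step 11. The phenoxide that forms first makes enolisation of the ketone slow, so the electron-rich aldehyde may be lost to Cannizzaro disproportionation before it condenses, and the chalcone may close to the flavanone during acidification. The fallback masks the phenol during the condensation. Setting out from 21, NaH (1.05 equiv) and chloromethyl methyl ether in DMF at 0 °C should etherify only the phenoxide to give 1-[(2R)-2-(2-hydroxypropan-2-yl)-6-(methoxymethoxy)-2,3-dihydro-1-benzofuran-5-yl]ethan-1-one F4. Claisen–Schmidt condensation of F4 with 22 (KOH, EtOH, rt) should then proceed through the methoxymethyl-protected aldol adduct F5 to the methoxymethyl-protected chalcone F6. Finally 3 M HCl in MeOH at rt cleaves the acetal, which the ortho carbonyl group activates, and gives target 24.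

Step 9. Oxidative addition of palladium into the electron-rich, ortho-alkoxylated aryl bromide may be slow, so that protodestannylation of the stannane takes over. The fallback acylates an aryllithium instead of cross-coupling. Setting out from 18, n-BuLi (2.2 equiv, THF, −78 °C) deprotonates the tertiary alcohol and exchanges bromine for lithium to give lithium 2-[(2R)-6-(benzyloxy)-5-lithio-2,3-dihydro-1-benzofuran-2-yl]propan-2-olate F7. Addition of F7 to N-methoxy-N-methylacetamide gives the chelated tetrahedral adduct F8 (Weinreb ketone synthesis), which cannot add a second time, and aqueous work-up releases ketone 20, where the route is rejoined.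

Further compounds
F1 | step 7 | racemic 4-(benzyloxy)-5-bromo-2-[2-(dimethylsulfonio)-3-ethoxy-3-oxopropyl]phenolate | CCOC(=O)C(Cc1cc(Br)c(OCc2ccccc2)cc1[O-])[S+](C)C
F2 | step 7 | racemic ethyl 6-(benzyloxy)-5-bromo-2,3-dihydro-1-benzofuran-2-carboxylate | CCOC(=O)C1Cc2cc(Br)c(OCc3ccccc3)cc2O1
F3 | step 7 | ethyl (2S)-6-(benzyloxy)-5-bromo-2,3-dihydro-1-benzofuran-2-carboxylate | CCOC(=O)[C@@H]1Cc2cc(Br)c(OCc3ccccc3)cc2O1
F4 | step 11 | 1-[(2R)-2-(2-hydroxypropan-2-yl)-6-(methoxymethoxy)-2,3-dihydro-1-benzofuran-5-yl]ethan-1-one | CC(C)(O)[C@H]1Cc2cc(C(C)=O)c(OCOC)cc2O1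
F5 | step 11 | 3-(2,2-dimethyl-3,4-dihydro-2H-1-benzopyran-6-yl)-3-hydroxy-1-[(2R)-2-(2-hydroxypropan-2-yl)-6-(methoxymethoxy)-2,3-dihydro-1-benzofuran-5-yl]propan-1-one | CC1(C)CCc2cc(C(O)CC(=O)c3cc4c(cc3OCOC)O[C@@H](C(C)(C)O)C4)ccc2O1
F6 | step 11 | (2E)-3-(2,2-dimethyl-3,4-dihydro-2H-1-benzopyran-6-yl)-1-[(2R)-2-(2-hydroxypropan-2-yl)-6-(methoxymethoxy)-2,3-dihydro-1-benzofuran-5-yl]prop-2-en-1-one | CC1(C)CCc2cc(/C=C/C(=O)c3cc4c(cc3OCOC)O[C@@H](C(C)(C)O)C4)ccc2O1
F7 | step 9 | lithium 2-[(2R)-6-(benzyloxy)-5-lithio-2,3-dihydro-1-benzofuran-2-yl]propan-2-olate | [Li]OC(C)(C)[C@H]1Cc2cc([Li])c(OCc3ccccc3)cc2O1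
F8 | step 9 | dilithium salt of 2-[(2R)-6-(benzyloxy)-5-{1-hydroxy-1-[methoxy(methyl)amino]ethyl}-2,3-dihydro-1-benzofuran-2-yl]propan-2-ol | [Li]OC(C)(C)[C@H]1Cc2cc(C(C)(O[Li])N(C)OC)c(OCc3ccccc3)cc2O1
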